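**Retrosynthetic overview**

- Feature: in the oxolan-2-one ring (O1, carbonyl C2, C3, C4, C5) the only stereocentre, C4, carries two CH2 groups, ring carbon C5 (bonded to O1) and the exocyclic benzylic CH2. If both start as the two CH2 arms of an oxetan-3-yl group on C3, C4 is prochiral.
- Late disconnections: the phenolic O–Si bond, then the CH2–aryl bond to ring B (Negishi coupling of a lactone CH2ZnI with 5-iodo-1,2,3-trimethoxybenzene), back through the iodide to a 4-(hydroxymethyl) lactone.
- Key disconnection: O1–C5, made by opening the oxetane with the geminal carboxylic acid under a chiral phosphoric acid. This single step forms the lactone and fixes C4.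
- The oxetanyl acrylic acid comes from a (Z)-α-bromocinnamate (bromo-Wittig on silylated syringaldehyde) and oxetan-3-ylzinc iodide (Negishi, retention), followed by mild ester cleavage.
- Ring order: rings A and B and the oxetane are purchased; the lactone is the only ring formed (step 5).

Key step: step 5

Remark: the sense of induction of the phosphoric acid cannot be predicted with confidence. The (R)-catalyst is written, and its mirror image is to be used without other change if the first run shows the opposite sense.

**Route**

Step 1
Reactants: 1 syringaldehyde (4-hydroxy-3,5-dimethoxybenzaldehyde)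
Product: 2 3,5-dimethoxy-4-(triisopropylsilyloxy)benzaldehyde
Conditions: i-Pr3SiCl, imidazole, DMF, rt
Reagents that add atoms: triisopropylsilyl chloride, CC(C)[Si](Cl)(C(C)C)C(C)C
Why: Imidazole-promoted O-silylation of the phenol should go cleanly despite the two flanking methoxy groups, and the bulky aryl silyl ether removes the only acidic proton before the organozinc steps while staying inert to the tin hydroxide, the phosphoric acid and the Appel reagents.

Step 2
Reactants: 2 3,5-dimethoxy-4-(triisopropylsilyloxy)benzaldehyde
Product: 3 methyl (Z)-2-bromo-3-[3,5-dimethoxy-4-(triisopropylsilyloxy)phenyl]prop-2-enoate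
Conditions: Ph3P=CHCO2Me, NBS, CH2Cl2, −20 °C; then 2, K2CO3, −20 °C → rt
Reagents that add atoms: methyl (triphenylphosphoranylidene)acetate, COC(=O)C=P(c1ccccc1)(c1ccccc1)c1ccccc1; N-bromosuccinimide, O=C1CCC(=O)N1Br
Why: In this halogenation–Wittig olefination the stabilised ylide is brominated at carbon by NBS and the resulting bromo ylide condenses with the aldehyde so that the aryl group ends up trans to the ester and therefore cis to bromine (Z), the minor E isomer being removed by chromatography.

Step 3
Reactants: 3 methyl (Z)-2-bromo-3-[3,5-dimethoxy-4-(triisopropylsilyloxy)phenyl]prop-2-enoate; 4 3-iodooxetane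
Product: 6 methyl (E)-3-[3,5-dimethoxy-4-(triisopropylsilyloxy)phenyl]-2-(oxetan-3-yl)prop-2-enoate, via oxetan-3-ylzinc iodide 5 (not isolated)
Conditions: Zn dust (activated with BrCH2CH2Br and Me3SiCl), LiCl, THF, 40 °C; then 3, Pd2(dba)3 (2.5 mol%), SPhos (10 mol%), THF, 50 °C
Reagents that add atoms: none
Why: Negishi coupling: zinc inserts into the C–I bond of 4, zerovalent palladium adds to the activated alkenyl C–Br bond of 3 and the sp2–sp3 bond forms with retention of alkene geometry, so the Z bromide should give the E ester with the aryl group still trans to CO2Me, while β-hydride elimination from the oxetan-3-yl palladium species would need a strained oxete and is not expected.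

Step 4
Reactants: 6 methyl (E)-3-[3,5-dimethoxy-4-(triisopropylsilyloxy)phenyl]-2-(oxetan-3-yl)prop-2-enoate
Product: 8 (E)-3-[3,5-dimethoxy-4-(triisopropylsilyloxy)phenyl]-2-(oxetan-3-yl)prop-2-enoic acid, via trimethylstannyl ester 7 (not isolated)
Conditions: Me3SnOH, ClCH2CH2Cl, 60 °C; then 0.01 M aq. KHSO4, 0 °C
Reagents that add atoms: trimethyltin hydroxide, C[Sn](C)(C)O
Why: Trimethyltin hydroxide ester cleavage delivers hydroxide to the methyl ester under near-neutral conditions that should leave the aryl silyl ether and the oxetane alone, and the acid is set free only in a short cold wash, taken through an acid–base extraction without chromatography and used at once so that uncatalysed ring closure has no time to occur.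

Step 5
Reactants: 8 (E)-3-[3,5-dimethoxy-4-(triisopropylsilyloxy)phenyl]-2-(oxetan-3-yl)prop-2-enoic acid
Product: 9 (R,E)-3-[3,5-dimethoxy-4-(triisopropylsilyloxy)benzylidene]-4-(hydroxymethyl)oxolan-2-one
Conditions: (R)-3,3'-bis(2,4,6-triisopropylphenyl)-1,1'-binaphthyl-2,2'-diyl hydrogen phosphate (10 mol%), toluene (0.02 M), −20 °C → 0 °C
Reagents that add atoms: none
Why: Proposed new method: the phosphoric acid is expected to hold the substrate at two points, its P–OH on the oxetane oxygen and its P=O on the carboxylic O–H, so that the carbonyl oxygen attacks one oxetane CH2 anti to the breaking C–O bond (SN2) while the proton is relayed through the phosphate, forming O1–C5 with release of the oxetane ring strain. The closest known reaction types are chiral phosphoric acid-catalysed desymmetrising openings of 3-substituted oxetanes by tethered alcohols or amines, phosphoric acid-catalysed openings of meso-epoxides by carboxylic acids through acid–acid heterodimers, and the uncatalysed thermal isomerisation of oxetane-carboxylic acids to lactones. The lactone closes in the 5-exo-tet mode, the leaving oxygen lying outside the new ring and becoming the hydroxyl of the CH2OH group. C4 is not a reacting centre; its configuration is decided by which of the two enantiotopic CH2 groups becomes C5, and that choice is made by the chiral pocket of the catalyst. The step needs enantiotopic-group selectivity and a catalysed rate well above self-catalysis by the substrate acid: allylic 1,3-strain with the cis aryl group should hold the oxetane C–H in the alkene plane so that the two CH2 arms flank the carboxyl group symmetrically for a two-point-bound catalyst to tell apart, and low temperature, high dilution and a non-polar solvent are chosen to suppress the background. Because acid and oxetane are geminal on C3, no alkene isomerisation is required and the E geometry should pass through unchanged.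

Step 6
Reactants: 9 (R,E)-3-[3,5-dimethoxy-4-(triisopropylsilyloxy)benzylidene]-4-(hydroxymethyl)oxolan-2-one
Product: 10 (S,E)-3-[3,5-dimethoxy-4-(triisopropylsilyloxy)benzylidene]-4-(iodomethyl)oxolan-2-one
Conditions: PPh3, I2, imidazole, CH2Cl2, 0 °C
Reagents that add atoms: iodine, II
Why: The Appel reaction converts the primary alcohol into the iodide through an alkoxyphosphonium ion under imidazole-buffered conditions without touching C4 (the descriptor changes only through the priority rules), and capping the hydroxyl at once removes the chance that it attacks the lactone carbonyl and exchanges the two CH2–O arms, which would racemise C4.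

Step 7
Reactants: 10 (S,E)-3-[3,5-dimethoxy-4-(triisopropylsilyloxy)benzylidene]-4-(iodomethyl)oxolan-2-one; 11 5-iodo-1,2,3-trimethoxybenzene
Product: 13 (S,E)-3-[3,5-dimethoxy-4-(triisopropylsilyloxy)benzylidene]-4-(3,4,5-trimethoxybenzyl)oxolan-2-one, via alkylzinc iodide 12 (not isolated)
Conditions: Zn dust, I2 (cat.), DMF, rt; then 11, Pd2(dba)3 (2.5 mol%), SPhos (10 mol%), DMF, rt → 40 °C
Reagents that add atoms: none
Why: Negishi coupling of a primary alkylzinc iodide: zinc inserts into the C–I bond in DMF, the organozinc tolerates the lactone, the enoate and the silyl ether and has no β-leaving group, and with SPhos on palladium reductive elimination to the aryl–CH2 bond should outrun β-hydride elimination, leaving C4 untouched.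

Step 8
Reactants: 13 (S,E)-3-[3,5-dimethoxy-4-(triisopropylsilyloxy)benzylidene]-4-(3,4,5-trimethoxybenzyl)oxolan-2-one
Product: 14 (S,E)-3-(4-hydroxy-3,5-dimethoxybenzylidene)-4-(3,4,5-trimethoxybenzyl)oxolan-2-one
Conditions: Bu4NF, AcOH (1:1), THF, 0 °C
Reagents that add atoms: none
Why: Fluoride-induced cleavage of the aryl silyl ether is fast, and the acetic acid buffer should keep the phenoxide protonated so that neither lactone opening nor γ-deprotonation at C4 (racemisation or migration of the alkene into the ring) takes place.

**Compound list**

1 | syringaldehyde (4-hydroxy-3,5-dimethoxybenzaldehyde) | COc1cc(C=O)cc(OC)c1O | starting material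
2 | 3,5-dimethoxy-4-(triisopropylsilyloxy)benzaldehyde | COc1cc(C=O)cc(OC)c1O[Si](C(C)C)(C(C)C)C(C)C | intermediate
3 | methyl (Z)-2-bromo-3-[3,5-dimethoxy-4-(triisopropylsilyloxy)phenyl]prop-2-enoate | COC(=O)/C(Br)=C/c1cc(OC)c(O[Si](C(C)C)(C(C)C)C(C)C)c(OC)c1 | intermediate
4 | 3-iodooxetane | IC1COC1 | starting material
5 | oxetan-3-ylzinc iodide | I[Zn]C1COC1 | intermediate
6 | methyl (E)-3-[3,5-dimethoxy-4-(triisopropylsilyloxy)phenyl]-2-(oxetan-3-yl)prop-2-enoate | COC(=O)/C(=C/c1cc(OC)c(O[Si](C(C)C)(C(C)C)C(C)C)c(OC)c1)C1COC1 | intermediate
7 | trimethylstannyl (E)-3-[3,5-dimethoxy-4-(triisopropylsilyloxy)phenyl]-2-(oxetan-3-yl)prop-2-enoate | C[Sn](C)(C)OC(=O)/C(=C/c1cc(OC)c(O[Si](C(C)C)(C(C)C)C(C)C)c(OC)c1)C1COC1 | intermediate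
8 | (E)-3-[3,5-dimethoxy-4-(triisopropylsilyloxy)phenyl]-2-(oxetan-3-yl)prop-2-enoic acid | OC(=O)/C(=C/c1cc(OC)c(O[Si](C(C)C)(C(C)C)C(C)C)c(OC)c1)C1COC1 | intermediate
9 | (R,E)-3-[3,5-dimethoxy-4-(triisopropylsilyloxy)benzylidene]-4-(hydroxymethyl)oxolan-2-one | COc1cc(/C=C2/C(=O)OC[C@H]2CO)cc(OC)c1O[Si](C(C)C)(C(C)C)C(C)C | intermediate
10 | (S,E)-3-[3,5-dimethoxy-4-(triisopropylsilyloxy)benzylidene]-4-(iodomethyl)oxolan-2-one | COc1cc(/C=C2/C(=O)OC[C@H]2CI)cc(OC)c1O[Si](C(C)C)(C(C)C)C(C)C | intermediate
11 | 5-iodo-1,2,3-trimethoxybenzene | COc1cc(I)cc(OC)c1OC | starting material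
12 | {[(S,E)-4-[3,5-dimethoxy-4-(triisopropylsilyloxy)benzylidene]-5-oxooxolan-3-yl]methyl}zinc iodide | COc1cc(/C=C2/C(=O)OC[C@H]2C[Zn]I)cc(OC)c1O[Si](C(C)C)(C(C)C)C(C)C | intermediate
13 | (S,E)-3-[3,5-dimethoxy-4-(triisopropylsilyloxy)benzylidene]-4-(3,4,5-trimethoxybenzyl)oxolan-2-one | COc1cc(/C=C2/C(=O)OC[C@H]2Cc2cc(OC)c(OC)c(OC)c2)cc(OC)c1O[Si](C(C)C)(C(C)C)C(C)C | intermediate
14 | (S,E)-3-(4-hydroxy-3,5-dimethoxybenzylidene)-4-(3,4,5-trimethoxybenzyl)oxolan-2-one | COc1cc(/C=C2/C(=O)OC[C@H]2Cc2cc(OC)c(OC)c(OC)c2)cc(OC)c1O | target

**Step count**

Total: 8 steps. Longest linear sequence: 8 steps (1 to 14); 4 and 11 are purchased and enter in steps 3 and 7.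

**Steps most likely to fail**

1. Step 5. The catalyst pocket may discriminate poorly between the two enantiotopic CH2 groups. Self-catalysed ring closure by the substrate acid may compete with the catalysed path. Acyl transfer between the two CH2–O arms of the product may erode the enantiomeric purity before the iodination. The fallback gives up catalytic stereocontrol in favour of resolution. It sets out from 8, which is warmed in toluene with diphenyl phosphate (10 mol%, 40 °C); this achiral acid-promoted isomerisation of an oxetane-carboxylic acid should give the racemic hydroxymethyl lactone F1. Preparative chromatography on a chiral stationary phase (cellulose tris(3,5-dimethylphenylcarbamate), CO2/2-propanol) then separates the (R)-enantiomer, which is compound 9, from the (S)-configured hydroxymethyl lactone F2. The route is rejoined at 9, which is iodinated without delay.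

2. Step 7. The transient homoallylic radical on the zinc surface may close onto C3 of the arylidene unit and reopen with skeletal rearrangement. The alkylzinc may be protonated before coupling. β-Hydride elimination may occur after transmetalation. The fallback reverses the polarity of the coupling so that the alkyl iodide enters by two-electron oxidative addition. It sets out from 11, which with Zn dust and LiCl in THF at 50 °C should give (3,4,5-trimethoxyphenyl)zinc iodide F3. F3 is coupled with iodide 10 using Pd2(dba)3, tricyclopentylphosphine and N-methylimidazole in THF/N-methylpyrrolidone at 80 °C, a Negishi coupling of an unactivated primary alkyl iodide with an arylzinc halide. The route is rejoined at 13.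

3. Step 4. The acid or its tin carboxylate may close onto the oxetane without stereocontrol during the warm cleavage or the acidic wash. The aryl silyl ether may be lost. The hindered ester may react sluggishly. The fallback reaches the acid by oxidation instead of hydrolysis. It sets out from 6, which diisobutylaluminium hydride (CH2Cl2, −78 °C) should reduce to (E)-3-[3,5-dimethoxy-4-(triisopropylsilyloxy)phenyl]-2-(oxetan-3-yl)prop-2-en-1-ol F4. MnO2 (CH2Cl2, rt) oxidises this to (E)-3-[3,5-dimethoxy-4-(triisopropylsilyloxy)phenyl]-2-(oxetan-3-yl)prop-2-enal F5. Pinnick oxidation (NaClO2, NaH2PO4, 2-methyl-2-butene, t-BuOH/H2O, 0 °C) then gives the acid cold at about pH 4. The route is rejoined at 8.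

**Further compounds**

F1 | step 5 | racemic (E)-3-[3,5-dimethoxy-4-(triisopropylsilyloxy)benzylidene]-4-(hydroxymethyl)oxolan-2-one | COc1cc(/C=C2/C(=O)OCC2CO)cc(OC)c1O[Si](C(C)C)(C(C)C)C(C)C
F2 | step 5 | (S,E)-3-[3,5-dimethoxy-4-(triisopropylsilyloxy)benzylidene]-4-(hydroxymethyl)oxolan-2-one | COc1cc(/C=C2/C(=O)OC[C@@H]2CO)cc(OC)c1O[Si](C(C)C)(C(C)C)C(C)C
F3 | step 7 | (3,4,5-trimethoxyphenyl)zinc iodide | COc1cc([Zn]I)cc(OC)c1OC
F4 | step 4 | (E)-3-[3,5-dimethoxy-4-(triisopropylsilyloxy)phenyl]-2-(oxetan-3-yl)prop-2-en-1-ol | OC/C(=C/c1cc(OC)c(O[Si](C(C)C)(C(C)C)C(C)C)c(OC)c1)C1COC1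
F5 | step 4 | (E)-3-[3,5-dimethoxy-4-(triisopropylsilyloxy)phenyl]-2-(oxetan-3-yl)prop-2-enal | O=C/C(=C/c1cc(OC)c(O[Si](C(C)C)(C(C)C)C(C)C)c(OC)c1)C1COC1
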